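The ratio of protic impurity to solid substrate charged, 0.500 in the flask, is the number to read first.

| setting | south | east | flask |
|---|---|---|---|
| solid substrate | 2.1 M | 1.5 M | 1.5 M |
| coupling partner | 1.2 M | 1.2 M | 1.20 M |
| protic impurity | 0.75 M | 1.1 M | 0.750 M |
| remark | run made earlier | run made earlier |  |
| time |  |  | 12 h |

- south (time / h: target / %): 0.833: 4.3; 2.00: 15.4; 4.00: 31.6; 10.0: 52.6
- east (time / h: target / %): 1.33: 12.7; 3.00: 24.5; 6.00: 27.3; 10.0: 27.9

(standard deviation of a reading: 0.3 percentage points)

- solid, in amounts per volume of the solution: solid substrate
- the earlier runs were read with a standard deviation of 0.3 percentage points
- at the start none of the solid substrate is in solution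

* how much target there is at 12 h, in percent of the solid substrate charged
* the change that raises the amount of target at 12 h, in percent of the solid substrate charged most ("none" if none brings more than 2 percentage points) (birch / maple / ash / none)
* amount of target at 12 h, in percent of the solid substrate charged, after ash

- birch: doubling the solubility of the solid substrate, all else as stated
- maple: doubling the amount of coupling partner, all else as stated
- ash: doubling the dissolution coefficient of the solid substrate, all else as stated

The east readings stand flat, 27.3% at 6.00 h and 27.9% at 10.0 h, close to the 26.7% that remains of its solid substrate if protic impurity removes it one for one. Impurity then looks like the limiting reagent of that loss, since in the flask 0.750 M stands against 1.5 M. Call the substrate charge minus the impurity charge, as a share of the substrate charge, the free share: 50.0% in the flask. The south run made 1.10 M of target by 10.0 h, more than the flask's 0.750 M of free substrate, from the same coupling partner and impurity charges. The reckoning here therefore expects the free share at 12 h, after ash too, and "none" as the best change.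

The forecast gives 49%, 49.4% after ash, and maple, with “a borderline gain of about 2 points”, so the two part on the choice.

The flask gives 49.9%, 50.0% after ash, and none: birch adds 0.13 percentage points, maple 0.11 points, ash 0.072 points.

    dissolved substrate + coupling partner → target (k = 3.20 × 10⁻⁴ /M/s)
    solid substrate + protic impurity → quenched substrate (k = 0.00310 /M/s)
    solid substrate ⇌ dissolved substrate, rate k3*(cs3 - [dissolved substrate]) while solid is left; crystals form when [dissolved substrate] > cs3 (solubility = 0.640 M, k = 1.40 × 10⁻⁴ /s)
    coupling partner → decomposition product (k = 6.00 × 10⁻⁷ /s)

The flask's target matches the free share of 50.0%. The neighbour flask, with 0.60 M of solid substrate, has a free share of −25.0%, yet it gives 24.7%. There the substrate is gone, 0% left, while 40% of the protic impurity remains. So the balance of the neighbour flask counts the impurity consumed, 0.450 M, which leaves 0.148 M of substrate, or 24.7% of its charge, against target of 24.7%.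

(All runs were computed for an exercise; noise was put on by code.)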